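**Assumptions (one line each)**
- The target SMILES has no stereocentres (it is achiral), so no enantiomer has to be set.
- In step 4, the phenol flanked by an aromatic H closes the chromone faster than the phenol flanked by the prenyl group. I assume this steric and acidity bias gives mainly the 6-prenyl isomer, with the minor 8-prenyl isomer removable by chromatography.
- All building blocks are commercial: phloroacetophenone, prenyl bromide, MOMCl, DMF-DMA, I2, prenal, 6-bromoveratraldehyde, mCPBA, TBSCl and B2pin2.

**Retrosynthesis**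
1. Final step: global MOM removal from the protected benzofuro[2,3-b]chromenone (5-OMOM and catechol bis-MOM).
2. The furan ring is formed last, by a proposed Pd(II)-catalysed dehydrogenative C2–H etherification of a 2'-hydroxyisoflavone (new C2–O bond).
3. The isoflavone comes from Suzuki coupling of a 3-iodochromone (A ring already carrying 5-OH, 6-prenyl and the 7,8-dimethylpyran) with a 2-silyloxy-4,5-bis(MOMO)phenyl-Bpin.
4. A ring order: C-prenylation of phloroacetophenone, then chromone ring (enaminone/I2), then dimethylpyran ring (boronate-mediated prenal annulation at the only free C8).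
5. B ring: 6-bromoveratraldehyde, then demethylation, MOM protection, Baeyer–Villiger (Dakin-type), TBS protection and Miyaura borylation.

**Route**

**Step 1**
Reactants: 1 (2,4,6-trihydroxyacetophenone); 2 (prenyl bromide)
Product: 3 (1-(2,4,6-trihydroxy-3-prenylphenyl)ethanone)
Conditions: KOH, H2O/MeOH, 0 °C → rt
Reagents that add atoms: prenyl bromide CC(C)=CCBr (compound 2, listed as reactant)
Why: Phenolate C-alkylation of phloroacetophenone; C3 and C5 are equivalent, so the regiochemistry is unique. No stereocentre is formed.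

**Step 2**
Reactants: 3; 4 (MOMCl)
Product: 5 (1-[2,6-dihydroxy-4-(methoxymethoxy)-3-prenylphenyl]ethanone)
Conditions: MOMCl (1.05 equiv), DIPEA, CH2Cl2, 0 °C
Reagents that add atoms: chloromethyl methyl ether ClCOC (compound 4)
Why: Selective alkylation of the acidic, non-chelated 4-OH (the two chelated OHs are untouched); this also prevents O-methylation by DMF-DMA in step 3. No stereocentre.

**Step 3**
Reactants: 5; 6 (DMF-DMA)
Product: 7 ((E)-3-(dimethylamino)-1-[2,6-dihydroxy-4-MOMO-3-prenylphenyl]prop-2-en-1-one)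
Conditions: DMF-DMA (3 equiv), toluene, 110 °C
Reagents that add atoms: DMF-DMA CN(C)C(OC)OC (compound 6)
Why: Enaminone formation at the acetyl methyl group (Bredereck/Gammill type). No stereocentre.

**Step 4**
Reactants: 7; 8 (I2)
Product: 9 (5-hydroxy-3-iodo-7-(methoxymethoxy)-6-prenylchromone)
Conditions: I2 (1.3 equiv), CHCl3, rt, then aq. Na2S2O3
Reagents that add atoms: iodine II (compound 8)
Why: Gammill iodocyclisation: α-iodination of the enaminone, then oxa-Michael and elimination of Me2NH; closure through the less hindered OH next to the aromatic H places the prenyl at C6 beside the 5-OH (regiochemical assumption above). No stereocentre.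

**Step 5**
Reactants: 9
Product: 10 (5,7-dihydroxy-3-iodo-6-prenylchromone)
Conditions: 3 M HCl, THF/MeOH 1:1, 40 °C
Reagents that add atoms: none
Why: Mild acidic cleavage of the aryl MOM ether; the chelated 5-OH and the prenyl group survive. No stereocentre.

**Step 6**
Reactants: 10; 11 (prenal)
Product: 12 (5-hydroxy-3-iodo-6-prenyl-7,8-(2,2-dimethyl-2H-pyrano)chromone)
Conditions: 11 (3 equiv), PhB(OH)2 (1.5 equiv), EtCO2H (0.3 equiv), PhMe, 110 °C, Dean–Stark
Reagents that add atoms: prenal CC(C)=CC=O (compound 11, listed as reactant)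
Why: Boronate-templated ortho-quinone-methide/6π-electrocyclisation chromene synthesis; C6 is blocked and the 5-OH is chelated, so only C8 next to the 7-OH reacts. No stereocentre (the C2' gem-dimethyl carbon is not a stereocentre).

**Step 7**
Reactants: 13 (2-bromo-4,5-dimethoxybenzaldehyde)
Product: 14 (2-bromo-4,5-dihydroxybenzaldehyde)
Conditions: BBr3 (3 equiv), CH2Cl2, −78 °C → rt
Reagents that add atoms: none
Why: BBr3 aryl methyl ether cleavage; the aryl bromide and aldehyde survive.

**Step 8**
Reactants: 14; 4 (MOMCl)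
Product: 15 (2-bromo-4,5-bis(methoxymethoxy)benzaldehyde)
Conditions: MOMCl (2.5 equiv), DIPEA, CH2Cl2, 0 °C → rt
Reagents that add atoms: MOMCl ClCOC (compound 4)
Why: Standard bis-MOM protection of the catechol.

**Step 9**
Reactants: 15; 16 (mCPBA)
Product: 17 (2-bromo-4,5-bis(methoxymethoxy)phenol)
Conditions: mCPBA (1.5 equiv), CH2Cl2, 0 °C → rt; then K2CO3, MeOH
Reagents that add atoms: mCPBA OOC(=O)c1cccc(Cl)c1 (compound 16; the inserted O stays as the phenol O)
Why: Baeyer–Villiger (Dakin-type) oxidation of the electron-rich aldehyde gives the aryl formate, which methanolysis converts to the phenol.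

**Step 10**
Reactants: 17; 18 (TBSCl)
Product: 19 (aryl TBS ether of 2-bromo-4,5-bis(MOMO)phenol)
Conditions: TBSCl (1.2 equiv), imidazole, DMF, rt
Reagents that add atoms: TBSCl CC(C)(C)[Si](C)(C)Cl (compound 18)
Why: Silylation gives a protecting group that is orthogonal to MOM (removable later by fluoride).

**Step 11**
Reactants: 19; 20 (B2pin2)
Product: 21 (2-(TBSO)-4,5-bis(MOMO)phenyl-Bpin)
Conditions: B2pin2 (1.2 equiv), Pd(dppf)Cl2 (5 mol%), KOAc, dioxane, 90 °C
Reagents that add atoms: bis(pinacolato)diboron CC1(C)OB(OC1(C)C)B1OC(C)(C)C(C)(C)O1 (compound 20)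
Why: Miyaura borylation of the aryl bromide.

**Step 12**
Reactants: 12; 21
Product: 22 (isoflavone: 5-OH, 6-prenyl, 7,8-dimethylpyrano; B ring 2'-OTBS, 4',5'-bis-OMOM)
Conditions: Pd(PPh3)4 (5 mol%), K3PO4 (3 equiv), dioxane/H2O 10:1, 80 °C
Reagents that add atoms: none
Why: Suzuki–Miyaura coupling at the C3–I bond of the chromone forms the isoflavone C3–C1' bond. No stereocentre.

**Step 13**
Reactants: 22; 4 (MOMCl)
Product: 23 (5-O-MOM isoflavone)
Conditions: NaH (1.3 equiv), DMF, 0 °C; then MOMCl (1.5 equiv)
Reagents that add atoms: MOMCl ClCOC (compound 4)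
Why: The chelated 5-OH next to the prenyl group is masked so that it cannot undergo Wacker-type cyclisation onto the prenyl group, or oxidation, in step 15.

**Step 14**
Reactants: 23
Product: 24 (2'-hydroxyisoflavone; 5-OMOM, 4',5'-bis-OMOM)
Conditions: TBAF (1.2 equiv), AcOH (1.2 equiv), THF, 0 °C
Reagents that add atoms: none
Why: Buffered fluoride removes only the aryl TBS group; the MOM ethers are unaffected.

**Step 15**
Reactants: 24
Product: 25 (5,6-bis-OMOM benzofuro[2,3-b]chromenone; A ring 5-OMOM, 6-prenyl, 7,8-dimethylpyrano)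
Conditions: Pd(OAc)2 (10 mol%), Cu(OAc)2 (20 mol%), PivOH (30 mol%), DMA, O2 (1 atm), 90 °C
Reagents that add atoms: none (O2 is the terminal oxidant; net loss of H2)
Why: Proposed new method: the 2'-OH, as a Pd(II) phenoxide, directs concerted metalation–deprotonation at the chromone C2–H through a six-membered oxapalladacycle, and C–O reductive elimination (Pd(II)/Cu/O2 turnover) closes the five-membered furan to give the 2-aryloxychromone acetal carbon; the closest known reactions are phenol-directed Pd(II) C–H activation/C–O cyclisation of 2-arylphenols to dibenzofurans and the aerobic Pd(II) Wacker-type dehydrogenative cyclisation of 2'-hydroxydihydrochalcones to flavones, here extended to the β-C–H of a vinylogous-ester chromone, which is not known; no stereocentre is formed.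

**Step 16**
Reactants: 25
Product: 26 (Euchretin G)
Conditions: 2 M HCl, THF/MeOH 1:1, 40 °C, N2
Reagents that add atoms: none
Why: Acidic hydrolysis of the three aryl MOM ethers releases the catechol and the chelated 5-OH; the prenyl group and the dimethylchromene tolerate brief mild acid.

**Compound list**

| No. | Name | SMILES | Role |
|---|---|---|---|
| 1 | 2,4,6-trihydroxyacetophenone | CC(=O)c1c(O)cc(O)cc1O | starting material |
| 2 | prenyl bromide | CC(C)=CCBr | starting material |
| 3 | 1-(2,4,6-trihydroxy-3-prenylphenyl)ethanone | CC(=O)c1c(O)cc(O)c(CC=C(C)C)c1O | intermediate |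
| 4 | chloromethyl methyl ether (MOMCl) | ClCOC | starting material |
| 5 | 1-[2,6-dihydroxy-4-(methoxymethoxy)-3-prenylphenyl]ethanone | CC(=O)c1c(O)cc(OCOC)c(CC=C(C)C)c1O | intermediate |
| 6 | DMF dimethyl acetal | CN(C)C(OC)OC | starting material |
| 7 | (E)-enaminone of 5 | CN(C)/C=C/C(=O)c1c(O)cc(OCOC)c(CC=C(C)C)c1O | intermediate |
| 8 | iodine | II | starting material |
| 9 | 5-hydroxy-3-iodo-7-(MOMO)-6-prenylchromone | O=c1c(I)coc2cc(OCOC)c(CC=C(C)C)c(O)c12 | intermediate |
| 10 | 5,7-dihydroxy-3-iodo-6-prenylchromone | O=c1c(I)coc2cc(O)c(CC=C(C)C)c(O)c12 | intermediate |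
| 11 | 3-methylbut-2-enal (prenal) | CC(C)=CC=O | starting material |
| 12 | 5-hydroxy-3-iodo-6-prenyl-7,8-(2,2-dimethylpyrano)chromone | CC(C)=CCc1c2c(c3occ(I)c(=O)c3c1O)C=CC(C)(C)O2 | intermediate |
| 13 | 2-bromo-4,5-dimethoxybenzaldehyde | COc1cc(C=O)c(Br)cc1OC | starting material |
| 14 | 2-bromo-4,5-dihydroxybenzaldehyde | O=Cc1cc(O)c(O)cc1Br | intermediate |
| 15 | 2-bromo-4,5-bis(MOMO)benzaldehyde | O=Cc1cc(OCOC)c(OCOC)cc1Br | intermediate |
| 16 | mCPBA | OOC(=O)c1cccc(Cl)c1 | starting material |
| 17 | 2-bromo-4,5-bis(MOMO)phenol | Oc1cc(OCOC)c(OCOC)cc1Br | intermediate |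
| 18 | TBSCl | CC(C)(C)[Si](C)(C)Cl | starting material |
| 19 | aryl TBS ether of 17 | CC(C)(C)[Si](C)(C)Oc1cc(OCOC)c(OCOC)cc1Br | intermediate |
| 20 | bis(pinacolato)diboron | CC1(C)OB(OC1(C)C)B1OC(C)(C)C(C)(C)O1 | starting material |
| 21 | 2-(TBSO)-4,5-bis(MOMO)phenyl-Bpin | CC(C)(C)[Si](C)(C)Oc1cc(OCOC)c(OCOC)cc1B1OC(C)(C)C(C)(C)O1 | intermediate |
| 22 | 2'-OTBS-4',5'-bis-OMOM isoflavone, 5-OH | CC(C)=CCc1c2c(c3occ(-c4cc(OCOC)c(OCOC)cc4O[Si](C)(C)C(C)(C)C)c(=O)c3c1O)C=CC(C)(C)O2 | intermediate |
| 23 | 5-O-MOM analogue of 22 | CC(C)=CCc1c2c(c3occ(-c4cc(OCOC)c(OCOC)cc4O[Si](C)(C)C(C)(C)C)c(=O)c3c1OCOC)C=CC(C)(C)O2 | intermediate |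
| 24 | 2'-hydroxy isoflavone (5-OMOM, 4',5'-bis-OMOM) | CC(C)=CCc1c2c(c3occ(-c4cc(OCOC)c(OCOC)cc4O)c(=O)c3c1OCOC)C=CC(C)(C)O2 | intermediate |
| 25 | tris-MOM benzofuro[2,3-b]chromenone | CC(C)=CCc1c2c(c3oc4oc5cc(OCOC)c(OCOC)cc5c4c(=O)c3c1OCOC)C=CC(C)(C)O2 | intermediate |
| 26 | Euchretin G | CC(C)=CCc1c2c(c3oc4oc5cc(O)c(O)cc5c4c(=O)c3c1O)C=CC(C)(C)O2 | target |

**Totals:** 16 steps in total; longest linear sequence 11 steps (steps 1–6, then 12–16).

**Three steps most likely to fail**
1. **Step 15 (proposed new Pd step).** The electron-rich phenol may oxidatively dimerise, or Pd(II) may attack the prenyl or chromene alkene, giving low conversion.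
   - Fallback (known chemistry, C–O bond first and C–C last): form the 2-(methylthio)chromone from the A-ring acetophenone (NaH, CS2, MeI) and oxidise it to the 2-sulfone (mCPBA).
   - Displace the sulfone with 3,4-bis(MOMO)phenoxide, iodinate C3 (NIS), and close by intramolecular Pd direct arylation (Pd(OAc)2, PCy3·HBF4, K2CO3, DMA).
   - Finish with the same MOM removal.
2. **Step 4 (regiochemistry of the chromone closure).** The prenyl-flanked phenol could close instead, giving the 8-prenyl isomer.
   - Fallback (different order): start from phloroacetophenone plus prenal to give 6-acetyl-5,7-dihydroxy-2,2-dimethylchromene, then alkylate the less hindered 7-OH selectively (MOM), which forces closure through the 5-OH.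
   - Install the 6-prenyl last: NIS iodination at C6, Miyaura borylation, then Suzuki coupling with prenyl bromide.
3. **Step 12 (hindered Suzuki coupling; aryl OTBS may be base-labile).**
   - Fallback (different coupling partner): convert aryl bromide 19 to the aryl-SnBu3 (Pd-catalysed stannylation) and couple with iodochromone 12 under base-free Stille conditions (Pd(PPh3)4, CuI, DMF).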